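Retrosynthesis: unmask the C3 ketone from a dioxolane, then cut C9–C11 (ring B carbon to the OCH2 carbon of the umbelliferyl ether), then the C8–CH3 bond and the two C4–CH3 bonds. This leaves (S)-Wieland–Miescher ketone on one side and 7-(chloromethoxy)coumarin, made from umbelliferone, on the other.
Enabling feature: in ring B the array C11–C9–C8(CH3)=C7 is a homoallylic ether, the retron of an SE2' allylation. C9 lies next to quaternary C10, whose axial β-methyl closes the β face of C9.
Key event: a fluxional allylzinc spanning C7–C8–C9 (zinc on C7) is alkylated at C9 by ArOCH2Cl. This one event makes C9–C11, sets the axial 9α centre, fixes the alkene at C7=C8 and brings in the whole coumarin ether, starting from any mixture of allylic chloride isomers.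
Forward order: both rings come with the starting ketone. Ring A is finished first (C4 gem-dimethyl, trans fusion, C3 masked). Ring B is then taken from the C9 ketone to the 8-methyl enone, the allylic alcohol and the allylic chloride. Union and ketal hydrolysis end the route.
Stereochemistry: C10 comes from the starting material, C5 from axial protonation in the dissolving-metal reduction, and C9 from substrate-controlled α attack in the union.

Key step: step 12

Remark: drimane numbering is used for the decalin. C3 is the carbonyl carbon, C4 the gem-dimethyl carbon, C5 the ring-fusion CH, C7=C8 the alkene, C9 the CH bearing C11H2OAr, and C10 the methyl-bearing ring-fusion carbon. β is the face of the C10 methyl and α the opposite face. Ar = 2-oxo-2H-chromen-7-yl.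

Step 1
Reactants: 1 umbelliferone (7-hydroxy-2H-chromen-2-one)
Product: 2 7-(methylsulfanylmethoxy)-2H-chromen-2-one
Conditions: ClCH2SMe, K2CO3, NaI (cat.), DMF, rt
Reagents that add atoms: chloromethyl methyl sulfide, CSCCl
Why: Williamson etherification of the acidic 7-phenol with a reactive α-chloro sulfide should give the O,S-acetal without touching the lactone; no stereocenter is formed.

Step 2
Reactants: 2 7-(methylsulfanylmethoxy)-2H-chromen-2-one
Product: 3 7-(chloromethoxy)-2H-chromen-2-one
Conditions: SO2Cl2 (1.0 equiv), CH2Cl2, 0 °C; volatiles removed, used crude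
Reagents that add atoms: sulfuryl chloride, ClS(Cl)(=O)=O
Why: Chlorinolysis of an O,S-acetal, in which sulfur is chlorinated far faster than the electron-poor coumarin and the chlorosulfonium ion collapses to the aryl chloromethyl ether, leaving only volatile by-products.

Step 3
Reactants: 4 (S)-(+)-Wieland–Miescher ketone
Product: 5 (4aS,5S)-5-hydroxy-4a-methyl-4,4a,5,6,7,8-hexahydronaphthalen-2(3H)-one (9β-hydroxy enone)
Conditions: NaBH4 (0.3 equiv), EtOH, 0 °C
Reagents that add atoms: none
Why: Chemoselective borohydride reduction, in which the saturated C9 ketone is more electrophilic than the conjugated C3 carbonyl and hydride arrives from the α face opposite the C10 methyl, giving the 9β alcohol as a temporary stereocenter that masks C9 during the ring A work.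

Step 4
Reactants: 5 9β-hydroxy enone
Product: 6 4-(phenylsulfanylmethyl)-9β-hydroxy enone (PhSCH2 on the enone α-carbon C4)
Conditions: PhSH, 37% aq. HCHO, Et3N, EtOH, reflux
Reagents that add atoms: formaldehyde, C=O; thiophenol, Sc1ccccc1
Why: Kirk–Petrow reaction, in which the dienolate is hydroxymethylated at C4 and the derived 4-methylene species is trapped by thiophenol, installing the first C4 carbon as a stable CH2SPh group without a new stereocenter.

Step 5
Reactants: 6 4-(phenylsulfanylmethyl)-9β-hydroxy enone
Product: 8 9β-hydroxy-4,4,10β-trimethyl-trans-decalin-3-one (H5 α), via dilithium enolate alkoxide 7 (not isolated)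
Conditions: Li, NH3(l)/THF, −78 to −33 °C; then MeI (excess), −78 °C to rt; NH4Cl work-up
Reagents that add atoms: iodomethane, CI
Why: Dissolving-metal reductive alkylation of an enone, in which electron transfer saturates C4=C5 with axial protonation at C5 (H5 α, trans-decalin), expels thiophenolate and reduces the resulting 4-methylene ketone to the regiodefined C3–C4 enolate 7, whose C-methylation completes the gem-dimethyl group.

Step 6
Reactants: 8 9β-hydroxy-4,4,10β-trimethyl-trans-decalin-3-one
Product: 9 3,3-ethylenedioxy-4,4,10β-trimethyl-trans-decalin-9β-ol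
Conditions: HOCH2CH2OH, p-TsOH·H2O (cat.), benzene, Dean–Stark reflux
Reagents that add atoms: ethylene glycol, OCCO
Why: Acid-catalysed ketalisation with azeotropic removal of water masks the only carbonyl group as a dioxolane that is inert to bases, hydrides and organozinc reagents.

Step 7
Reactants: 9 3,3-ethylenedioxy-4,4,10β-trimethyl-trans-decalin-9β-ol
Product: 10 3,3-ethylenedioxy-4,4,10β-trimethyl-trans-decalin-9-one
Conditions: (n-Pr4N)RuO4 (5 mol %), NMO, 4 Å MS, CH2Cl2, rt
Reagents that add atoms: none
Why: Ley–Griffith oxidation converts the hindered secondary alcohol into the C9 ketone under neutral conditions that spare the ketal, and it removes the temporary C9 stereocenter.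

Step 8
Reactants: 10 3,3-ethylenedioxy-4,4,10β-trimethyl-trans-decalin-9-one
Product: 12 3,3-ethylenedioxy-4,4,8α,10β-tetramethyl-trans-decalin-9-one, via lithium enolate 11 (not isolated)
Conditions: LiN(i-Pr)2, THF, −78 °C; then MeI, −78 to 0 °C
Reagents that add atoms: iodomethane, CI
Why: Kinetic enolate alkylation, in which C10 is quaternary so deprotonation can occur only at C8, and MeI enters away from the axial C10 methyl to give the equatorial 8α-methyl ketone, a stereocenter erased in the next step.

Step 9
Reactants: 12 3,3-ethylenedioxy-4,4,8α,10β-tetramethyl-trans-decalin-9-one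
Product: 15 3,3-ethylenedioxy-11-nordrim-7-en-9-one (C7H=C8(CH3)–C9=O), via lithium enolate 13 (not isolated), via trimethylsilyl enol ether 14 (not isolated)
Conditions: LiN(i-Pr)2, THF, −78 to 0 °C; TMSCl; then Pd(OAc)2 (1.05 equiv), MeCN, rt
Reagents that add atoms: none
Why: Saegusa–Ito oxidation, in which the only possible enolate is silylated and palladation at C8 followed by syn β-hydride elimination toward ring carbon C7 should give the conjugated endocyclic 8-methyl enone.

Step 10
Reactants: 15 3,3-ethylenedioxy-11-nordrim-7-en-9-one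
Product: 16 3,3-ethylenedioxy-11-nordrim-7-en-9β-ol
Conditions: NaBH4, CeCl3·7H2O, MeOH, 0 °C
Reagents that add atoms: none
Why: Luche reduction gives clean 1,2-reduction with hydride from the α face (9β allylic alcohol), and this configuration is of no consequence because it is lost in steps 11 and 12.

Step 11
Reactants: 16 3,3-ethylenedioxy-11-nordrim-7-en-9β-ol
Product: 18 7α-chloro-3,3-ethylenedioxy-11-nordrim-8-ene (C8(CH3)=C9H), via allylic mesylate 17 (not isolated)
Conditions: MsCl, 2,4,6-collidine, LiCl, DMF, 0 °C; used without purification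
Reagents that add atoms: lithium chloride, [Li+].[Cl-]
Why: Mesylation with in situ chloride displacement of an allylic alcohol, in which the hindered C9 mesylate 17 should be displaced with allylic transposition (anti SN2', axial entry at C7) under buffered conditions that spare the ketal, and any 7β or C9 chloride formed alongside is equally usable in step 12.

Step 12
Reactants: 18 7α-chloro-3,3-ethylenedioxy-11-nordrim-8-ene; 3 7-(chloromethoxy)-2H-chromen-2-one
Product: 20 3,3-ethylenedioxy derivative of the target (9α-CH2OAr and C7=C8), via allylzinc chloride 19 (not isolated)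
Conditions: activated Zn dust, LiCl, THF, 0 to 25 °C; supernatant cannulated into 3 (1.5 equiv), THF, −78 to 0 °C
Reagents that add atoms: none
Why: Zinc inserts into the allylic C–Cl bond by electron transfer through the planar C7–C8–C9 allyl radical, and allylzinc 19 equilibrates rapidly by 1,3-metallotropic shifts, so both C7 epimers and the C9 regioisomer of 18 funnel into one reagent with zinc σ-bound to the less hindered C7. This reagent attacks the CH2 of 3, whose C–Cl bond is loosened by the Lewis acidic zinc, through its γ-carbon C9 in an SE2' process that forms C9–C11 and moves the double bond to C7=C8 in the same event. The closest known reaction type is the γ-selective substitution of α-chloro ethers by substituted allylic zinc halides, which gives branched homoallylic ethers; no ring is closed. The new stereocenter C9 is set by the substrate, because the axial β-methyl on the adjacent C10 blocks the β face and α attack is the axial, chair-like trajectory on the ring B half-chair; both a closed chloride-bridged transition state from the 7α-zinc epimer and an open anti transition state from the 7β epimer lead to this α attack, placing CH2OAr trans to the C10 methyl and cis to H5. The step needs γ- over α-selectivity, secured by the preference of the bulky solvated zinc for C7 over the neopentyl C9. It also needs chemoselectivity for the chloromethyl ether over the lactone, secured by the much higher reactivity of the α-chloro ether at −78 °C under inverse addition, with the C3 ketone masked as the dioxolane.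

Step 13
Reactants: 20 3,3-ethylenedioxy derivative of the target
Product: 21 target, 7-{[(1R,4aR,8aS)-2,5,5,8a-tetramethyl-6-oxo-1,4,4a,5,6,7,8,8a-octahydronaphthalen-1-yl]methoxy}-2H-chromen-2-one
Conditions: 1 M aq. HCl, THF, rt
Reagents that add atoms: water, O
Why: Acid-catalysed ketal hydrolysis, helped by relief of strain next to the C4 gem-dimethyl group, frees the C3 ketone while the aryl alkyl ether, the lactone, the trisubstituted alkene and the non-epimerisable C9 centre remain unaffected.

Compound list
1 | umbelliferone (7-hydroxy-2H-chromen-2-one) | Oc1ccc2ccc(=O)oc2c1 | starting material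
2 | 7-(methylsulfanylmethoxy)-2H-chromen-2-one | CSCOc1ccc2ccc(=O)oc2c1 | intermediate
3 | 7-(chloromethoxy)-2H-chromen-2-one | ClCOc1ccc2ccc(=O)oc2c1 | intermediate
4 | (S)-(+)-Wieland–Miescher ketone | C[C@]12CCC(=O)C=C1CCCC2=O | starting material
5 | (4aS,5S)-5-hydroxy-4a-methyl-4,4a,5,6,7,8-hexahydronaphthalen-2(3H)-one | O[C@H]1CCCC2=CC(=O)CC[C@]12C | intermediate
6 | 4-(phenylsulfanylmethyl)-9β-hydroxy enone | O[C@H]1CCCC2=C(CSc3ccccc3)C(=O)CC[C@]12C | intermediate
7 | dilithium C3–C4 enolate C9 alkoxide (H5 α) | [Li]O[C@H]1CCC[C@H]2C(C)=C(O[Li])CC[C@]12C | intermediate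
8 | 9β-hydroxy-4,4,10β-trimethyl-trans-decalin-3-one | O[C@H]1CCC[C@H]2C(C)(C)C(=O)CC[C@]12C | intermediate
9 | 3,3-ethylenedioxy-4,4,10β-trimethyl-trans-decalin-9β-ol | O[C@H]1CCC[C@H]2C(C)(C)C3(OCCO3)CC[C@]12C | intermediate
10 | 3,3-ethylenedioxy-4,4,10β-trimethyl-trans-decalin-9-one | O=C1CCC[C@H]2C(C)(C)C3(OCCO3)CC[C@]12C | intermediate
11 | lithium C8–C9 enolate of 10 | [Li]OC1=CCC[C@H]2C(C)(C)C3(OCCO3)CC[C@]12C | intermediate
12 | 3,3-ethylenedioxy-4,4,8α,10β-tetramethyl-trans-decalin-9-one | O=C1[C@H](C)CC[C@H]2C(C)(C)C3(OCCO3)CC[C@]12C | intermediate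
13 | lithium C8–C9 enolate of 12 | [Li]OC1=C(C)CC[C@H]2C(C)(C)C3(OCCO3)CC[C@]12C | intermediate
14 | trimethylsilyl enol ether of 12 | C[Si](C)(C)OC1=C(C)CC[C@H]2C(C)(C)C3(OCCO3)CC[C@]12C | intermediate
15 | 3,3-ethylenedioxy-11-nordrim-7-en-9-one | O=C1C(C)=CC[C@H]2C(C)(C)C3(OCCO3)CC[C@]12C | intermediate
16 | 3,3-ethylenedioxy-11-nordrim-7-en-9β-ol | O[C@H]1C(C)=CC[C@H]2C(C)(C)C3(OCCO3)CC[C@]12C | intermediate
17 | 9β-methanesulfonate of 16 | CS(=O)(=O)O[C@H]1C(C)=CC[C@H]2C(C)(C)C3(OCCO3)CC[C@]12C | intermediate
18 | 7α-chloro-3,3-ethylenedioxy-11-nordrim-8-ene | Cl[C@@H]1C[C@H]2C(C)(C)C3(OCCO3)CC[C@]2(C)C=C1C | intermediate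
19 | 3,3-ethylenedioxy-11-nordrim-8-en-7-ylzinc chloride (fluxional, LiCl-solvated) | Cl[Zn]C1C[C@H]2C(C)(C)C3(OCCO3)CC[C@]2(C)C=C1C | intermediate
20 | 3,3-ethylenedioxy derivative of the target | CC1=CC[C@H]2C(C)(C)C3(OCCO3)CC[C@]2(C)[C@@H]1COc1ccc2ccc(=O)oc2c1 | intermediate
21 | target (3-oxo, H5 α, 10β-CH3, 9α-CH2OAr, C7=C8) | CC1=CC[C@H]2C(C)(C)C(=O)CC[C@]2(C)[C@@H]1COc1ccc2ccc(=O)oc2c1 | target

Total step count: 13. Longest linear sequence: 11 (steps 3 to 13).

Steps most likely to fail

Step 12. The allylzinc may react through C7 after a metallotropic shift (loss of γ-selectivity). The facial bias at C9 may erode. Wurtz-type dimerisation may occur during the insertion, or the reagent may add to the lactone. The fallback sets out from 15 and returns at 20. It forms C9–C11 intramolecularly and attaches the aryl group afterwards.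
- Nucleophilic epoxidation (H2O2, NaOH, MeOH) from the α face should give the 7α,8α-epoxy ketone F1.
- Wharton transposition (N2H4·H2O, AcOH, MeOH) gives the 7α-hydroxy-8-ene F2.
- Alkylation (KH, ICH2SnBu3, THF) gives the stannylmethyl ether F3.
- Tin–lithium exchange (n-BuLi, THF, −78 °C) gives the lithiomethyl ether F4, which undergoes the suprafacial Still–Wittig [2,3]-rearrangement on the α face to the 9α-hydroxymethyl-7-ene F5.
- Mitsunobu etherification of F5 with 1 (PPh3, DIAD, THF) gives 20.

Step 11. The hindered allylic mesylate may ionise and lose a proton to a ring B diene, or the labile chloride may hydrolyse during handling. The fallback sets out from 16 and returns at 19. It avoids any allylic halide.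
- Acetylation (Ac2O, DMAP, pyridine) gives the 9β-acetate F6.
- Pd(PPh3)4-catalysed stannylation with Bu3SnAlEt2 places tin on the less hindered terminus and gives the 7α-tributylstannyl-8-ene F7.
- Tin–lithium exchange (n-BuLi, THF, −78 °C) gives the allyllithium F8.
- Transmetallation with ZnCl2 gives 19.

Step 9. Palladation at the fully substituted C8 may be sluggish, and β-hydride loss from the C8 methyl group would lead to the exocyclic methylene isomer. The fallback sets out from 10 and returns at 15. It bypasses step 8 by introducing the methyl group after the double bond.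
- Dehydrogenation of 10 with IBX (DMSO/toluene, 70 °C) can only give the endocyclic 7-en-9-one F9.
- α-Iodination (I2, pyridine, CH2Cl2) gives the 8-iodo enone F10.
- Suzuki–Miyaura methylation (MeB(OH)2, Pd(dppf)Cl2, K3PO4, dioxane, 80 °C) gives 15.

Further compounds
F1 | step 12 | 7α,8α-epoxy-3,3-ethylenedioxy-11-nordriman-9-one | C[C@]12O[C@@H]2C[C@H]3C(C)(C)C4(OCCO4)CC[C@]3(C)C1=O
F2 | step 12 | 3,3-ethylenedioxy-11-nordrim-8-en-7α-ol | O[C@@H]1C[C@H]2C(C)(C)C3(OCCO3)CC[C@]2(C)C=C1C
F3 | step 12 | 7α-(tributylstannylmethoxy)-3,3-ethylenedioxy-11-nordrim-8-ene | CCCC[Sn](CCCC)(CCCC)CO[C@@H]1C[C@H]2C(C)(C)C3(OCCO3)CC[C@]2(C)C=C1C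
F4 | step 12 | 7α-(lithiomethoxy)-3,3-ethylenedioxy-11-nordrim-8-ene | [Li]CO[C@@H]1C[C@H]2C(C)(C)C3(OCCO3)CC[C@]2(C)C=C1C
F5 | step 12 | 3,3-ethylenedioxy-9-epi-drim-7-en-11-ol (9α-CH2OH) | CC1=CC[C@H]2C(C)(C)C3(OCCO3)CC[C@]2(C)[C@@H]1CO
F6 | step 11 | 9β-acetoxy-3,3-ethylenedioxy-11-nordrim-7-ene | CC(=O)O[C@H]1C(C)=CC[C@H]2C(C)(C)C3(OCCO3)CC[C@]12C
F7 | step 11 | 7α-tributylstannyl-3,3-ethylenedioxy-11-nordrim-8-ene | CCCC[Sn](CCCC)(CCCC)[C@@H]1C[C@H]2C(C)(C)C3(OCCO3)CC[C@]2(C)C=C1C
F8 | step 11 | 3,3-ethylenedioxy-11-nordrim-8-en-7-yllithium | [Li]C1C[C@H]2C(C)(C)C3(OCCO3)CC[C@]2(C)C=C1C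
F9 | step 9 | 3,3-ethylenedioxy-4,4,10β-trimethyl-trans-octal-7-en-9-one | O=C1C=CC[C@H]2C(C)(C)C3(OCCO3)CC[C@]12C
F10 | step 9 | 8-iodo-3,3-ethylenedioxy-4,4,10β-trimethyl-trans-octal-7-en-9-one | O=C1C(I)=CC[C@H]2C(C)(C)C3(OCCO3)CC[C@]12C
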